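**Retrosynthetic overview** (azulene numbering: ring A = C1, C2, C3, C3a, C8a; ring B = C3a to C8a)

1. Target 21 comes from diol 19 by two late esterifications (secondary OH propanoylated, then tertiary OH acetylated). The diol travels from 9 to 18 as a cis-fused acetonide (temporary ring C).
2. Ring A is cut last at C1–C2 and C3=C3a: a one-pot Stetter addition of propanal to an exocyclic enone, then aldol condensation. This is possible because the C2 carbonyl and C3a (a latent ring-B ketone) are 1,4-related through C8a–C1, and C1 is a CH2 that can enter as the methylidene of a 2-methylidenecycloheptanone.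
3. The exocyclic enone is released from Mannich base 14, made from cycloheptenone 12 by face-selective conjugate reduction (sets C8) and aminomethylation of the regiodefined silyl enol ether.
4. Ring B is closed by ring-closing metathesis of dienone 11, which forms the C8=C8a double bond of 12.
5. The C5/C6 stereodiad comes from (S)-5-(hydroxymethyl)furan-2(5H)-one 1 by radical addition of propan-2-ol trans to the resident substituent, then epoxide opening with an isopropenyl nucleophile. Rings form in the order C, B, A.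

Key step: step 10

Remark: compound 1 is taken as a commercial chiral-pool material; its stereocentre becomes C6 of the target and is never touched.

**Route**

Step 1
Reactants: 1 (S)-5-(hydroxymethyl)furan-2(5H)-one
Product: 2 [(2S)-5-oxo-2,5-dihydrofuran-2-yl]methyl 4-methylbenzenesulfonate
Conditions: TsCl (1.2 equiv), pyridine, CH2Cl2, 0 °C
Reagents that add atoms: p-toluenesulfonyl chloride, Cc1ccc(cc1)S(Cl)(=O)=O
Why: Standard sulfonylation of the primary alcohol turns C–O into a leaving group for later use and does not involve the stereocentre.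

Step 2
Reactants: 2 [(2S)-5-oxo-2,5-dihydrofuran-2-yl]methyl 4-methylbenzenesulfonate; 3 propan-2-ol
Product: 4 [(2S,3S)-3-(2-hydroxypropan-2-yl)-5-oxooxolan-2-yl]methyl 4-methylbenzenesulfonate (2,3-trans lactone)
Conditions: Ph2CO (0.2 equiv), degassed propan-2-ol as solvent, hν (350 nm, Pyrex), 20 °C
Reagents that add atoms: none
Why: Benzophenone-sensitised hydrogen abstraction gives the nucleophilic 2-hydroxyprop-2-yl radical, which adds to the butenolide β-carbon anti to the resident substituent (photoinduced radical conjugate addition of alcohols to 5-substituted furan-2(5H)-ones), so the new stereocentre should be set trans by the existing one.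

Step 3
Reactants: 4 [(2S,3S)-3-(2-hydroxypropan-2-yl)-5-oxooxolan-2-yl]methyl 4-methylbenzenesulfonate
Product: 5 (4S)-5,5-dimethyl-4-[(2S)-oxiran-2-yl]oxolan-2-one
Conditions: K2CO3 (1.5 equiv), MeOH, 0 °C to 20 °C; neutral work-up
Reagents that add atoms: none
Why: Methoxide opens the lactone, the freed secondary alkoxide closes onto the CH2OTs carbon (3-exo-tet Williamson epoxide formation, no stereocentre touched), and the tertiary γ-hydroxy ester relactonises under the gem-dimethyl effect (lactone interchange).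

Step 4
Reactants: 5 (4S)-5,5-dimethyl-4-[(2S)-oxiran-2-yl]oxolan-2-one; 6 isopropenylmagnesium bromide
Product: 7 (4S)-4-[(1R)-1-hydroxy-3-methylbut-3-en-1-yl]-5,5-dimethyloxolan-2-one
Conditions: 6 (2 equiv), CuBr·SMe2 (10 mol %), THF, −40 °C to −20 °C; aq NH4Cl
Reagents that add atoms: none
Why: Copper-catalysed Grignard opening of a terminal epoxide at its CH2 carbon (SN2) should outrun addition to the lactone at low temperature and leaves both stereocentres untouched.

Step 5
Reactants: 7 (4S)-4-[(1R)-1-hydroxy-3-methylbut-3-en-1-yl]-5,5-dimethyloxolan-2-one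
Product: 8 (3S,4R)-4-hydroxy-3-(2-hydroxypropan-2-yl)-N-methoxy-N,6-dimethylhept-6-enamide
Conditions: MeNHOMe·HCl (3 equiv), AlMe3 (3 equiv), CH2Cl2, 0 °C to 20 °C; Rochelle salt work-up; crude used at once
Reagents that add atoms: N,O-dimethylhydroxylamine hydrochloride, CNOC.Cl
Why: Aminolysis of the γ-lactone with the aluminium amide (Weinreb amide formation) frees the tertiary alcohol, and either ring-chain lactone isomer of 7 would give the same amide.

Step 6
Reactants: 8 (3S,4R)-4-hydroxy-3-(2-hydroxypropan-2-yl)-N-methoxy-N,6-dimethylhept-6-enamide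
Product: 9 N-methoxy-N-methyl-2-[(5S,6R)-2,2,4,4-tetramethyl-6-(2-methylprop-2-en-1-yl)-1,3-dioxan-5-yl]acetamide
Conditions: 2-methoxypropene (3 equiv), PPTS (5 mol %), CH2Cl2, 0 °C
Reagents that add atoms: 2-methoxypropene, COC(C)=C
Why: Acid-catalysed ketalisation of the 1,3-diol closes the six-membered 1,3-dioxane (ring C) faster than the hydroxy amide can relactonise, and protects both oxygens for the organometallic and basic steps.

Step 7
Reactants: 9 N-methoxy-N-methyl-2-[(5S,6R)-2,2,4,4-tetramethyl-6-(2-methylprop-2-en-1-yl)-1,3-dioxan-5-yl]acetamide; 10 vinylmagnesium bromide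
Product: 11 1-[(5S,6R)-2,2,4,4-tetramethyl-6-(2-methylprop-2-en-1-yl)-1,3-dioxan-5-yl]but-3-en-2-one
Conditions: 10 (1.5 equiv), THF, −78 °C to 0 °C; inverse quench into cold aq NH4Cl
Reagents that add atoms: none
Why: Weinreb ketone synthesis, in which the chelated tetrahedral intermediate stops at single addition and the inverse quench keeps the released amine from adding to the new enone.

Step 8
Reactants: 11 1-[(5S,6R)-2,2,4,4-tetramethyl-6-(2-methylprop-2-en-1-yl)-1,3-dioxan-5-yl]but-3-en-2-one
Product: 12 (4aS,9aR)-2,2,4,4,8-pentamethyl-4a,5,9,9a-tetrahydro-4H-cyclohepta[d][1,3]dioxin-6-one (C7=C8 enone; the cis-fused acetonide of (5R,6S)-5-hydroxy-6-(2-hydroxypropan-2-yl)-3-methylcyclohept-2-en-1-one)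
Conditions: second-generation Hoveyda–Grubbs catalyst RuCl2(H2IMes)(=CH-C6H4-2-OiPr) (5 mol %), toluene (5 mM), 80 °C
Reagents that add atoms: none
Why: Ring-closing metathesis between the vinyl ketone and the 1,1-disubstituted alkene closes ring B as a trisubstituted cycloheptenone with loss of ethene, a ring size and substitution pattern within reach of this catalyst.

Step 9
Reactants: 12 (4aS,9aR)-2,2,4,4,8-pentamethyl-4a,5,9,9a-tetrahydro-4H-cyclohepta[d][1,3]dioxin-6-one
Product: 14 (4aS,7S,8S,9aR)-7-[(dimethylamino)methyl]-2,2,4,4,8-pentamethylhexahydro-4H-cyclohepta[d][1,3]dioxin-6(5H)-one, via dimethylphenylsilyl enol ether 13 (not isolated)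
Conditions: [(Ph3P)CuH]6 (3 mol %), PhMe2SiH (1.5 equiv), toluene, 20 °C; then [CH2=NMe2]I (2 equiv), CH2Cl2, 20 °C; aq NaHCO3
Reagents that add atoms: dimethylphenylsilane, C[SiH](C)c1ccccc1 (its silicon stays only in 13); N,N-dimethylmethyleneiminium iodide, C=[N+](C)C.[I-]
Why: Copper hydride conjugate reduction should deliver hydride to the β-carbon from the face opposite the cis-fused dioxane, placing the methyl group cis to the ring oxygen, and gives the regiodefined silyl enol ether, whose Mannich reaction with the preformed iminium salt puts CH2NMe2 on the α-carbon next to the methyl-bearing carbon and anti to the methyl group.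

Step 10
Reactants: 14 (4aS,7S,8S,9aR)-7-[(dimethylamino)methyl]-2,2,4,4,8-pentamethylhexahydro-4H-cyclohepta[d][1,3]dioxin-6(5H)-one; 15 propanal
Product: 18 acetonide of 19 (tricyclic enone: the hydroazulenone of 19 with O6 and the side-chain oxygen bridged by CMe2), via exocyclic enone 16 (not isolated), via 1,4-diketone 17 (not isolated)
Conditions: 3-benzyl-5-(2-hydroxyethyl)-4-methylthiazolium chloride (20 mol %), Et3N (1 equiv), EtOH, 80 °C, slow addition of 15 (4 equiv) under a N2 sweep; then 2 M aq NaOH, 70 °C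
Reagents that add atoms: none
Why: Heating the Mannich base with Et3N expels dimethylamine (E1cB) to give exocyclic enone 16 at low stationary concentration, and the thiazol-2-ylidene converts propanal into the Breslow intermediate, whose acyl-anion carbon adds 1,4 to the unsubstituted CH2 terminus of 16 to give 1,4-diketone 17 (Stetter reaction in its known variant that starts from Mannich bases). Hydroxide then enolises the ethyl ketone at its CH2 and the enolate attacks the ring ketone in a 5-(enolendo)-exo-trig aldol closure, formally disfavoured but well established for 1,4-diketones in hot alkali, and loss of water gives the tetrasubstituted enone of ring A (the cyclodehydration that turns 2-(2-oxoalkyl)cycloalkanones into fused cyclopentenones). The only new stereocentre, the ring-fusion CH (C8a), is epimerisable while α to the ring ketone in 17 and should settle trans to the neighbouring C8 methyl group before the aldol step fixes it. Regioselectivity of the aldol is secured by the substrate, because only attack of the ethyl-ketone enolate on the ring carbonyl leads to a dehydratable, conjugated product, whereas the alternative ring-enolate closure gives a bridged ketol that reverts. Chemoselectivity rests on the high acceptor reactivity of the β-unsubstituted exocyclic enone relative to propanal itself, helped by slow aldehyde addition, and the acetonide is inert to both bases.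

Step 11
Reactants: 18 acetonide of 19
Product: 19 (5S,6R,8S,8aR)-6-hydroxy-5-(2-hydroxypropan-2-yl)-3,8-dimethyl-4,5,6,7,8,8a-hexahydroazulen-2(1H)-one
Conditions: AcOH/H2O 4:1, 45 °C
Reagents that add atoms: none
Why: Acid-catalysed acetal hydrolysis under conditions that should leave the enone and the tertiary alcohol intact; no stereocentre is touched.

Step 12
Reactants: 19 (5S,6R,8S,8aR)-6-hydroxy-5-(2-hydroxypropan-2-yl)-3,8-dimethyl-4,5,6,7,8,8a-hexahydroazulen-2(1H)-one
Product: 20 (5S,6R,8S,8aR)-5-(2-hydroxypropan-2-yl)-3,8-dimethyl-2-oxo-1,2,4,5,6,7,8,8a-octahydroazulen-6-yl propanoate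
Conditions: (EtCO)2O (1.5 equiv), pyridine, DMAP (5 mol %), CH2Cl2, 0 °C
Reagents that add atoms: propanoic anhydride, CCC(=O)OC(=O)CC
Why: DMAP-catalysed acylation discriminates the secondary from the tertiary alcohol on steric grounds (chemoselective esterification).

Step 13
Reactants: 20 (5S,6R,8S,8aR)-5-(2-hydroxypropan-2-yl)-3,8-dimethyl-2-oxo-1,2,4,5,6,7,8,8a-octahydroazulen-6-yl propanoate
Product: 21 (5S,6R,8S,8aR)-5-[2-(acetyloxy)propan-2-yl]-3,8-dimethyl-2-oxo-1,2,4,5,6,7,8,8a-octahydroazulen-6-yl propanoate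
Conditions: Ac2O (5 equiv), Sc(OTf)3 (5 mol %), MeCN, −20 °C
Reagents that add atoms: acetic anhydride, CC(=O)OC(C)=O
Why: Lewis-acid-catalysed acylation with Sc(OTf)3 esterifies hindered tertiary alcohols at low temperature, where neither dehydration nor a shift of the neighbouring propanoyl group should compete.

**Compound list**

1 | (S)-5-(hydroxymethyl)furan-2(5H)-one | OC[C@H]1OC(=O)C=C1 | starting material
2 | [(2S)-5-oxo-2,5-dihydrofuran-2-yl]methyl 4-methylbenzenesulfonate | Cc1ccc(cc1)S(=O)(=O)OC[C@H]1OC(=O)C=C1 | intermediate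
3 | propan-2-ol | CC(C)O | starting material
4 | [(2S,3S)-3-(2-hydroxypropan-2-yl)-5-oxooxolan-2-yl]methyl 4-methylbenzenesulfonate | CC(C)(O)[C@H]1CC(=O)O[C@@H]1COS(=O)(=O)c2ccc(C)cc2 | intermediate
5 | (4S)-5,5-dimethyl-4-[(2S)-oxiran-2-yl]oxolan-2-one | CC1(C)OC(=O)C[C@H]1[C@H]2CO2 | intermediate
6 | isopropenylmagnesium bromide | C=C(C)[Mg]Br | starting material
7 | (4S)-4-[(1R)-1-hydroxy-3-methylbut-3-en-1-yl]-5,5-dimethyloxolan-2-one | CC1(C)OC(=O)C[C@H]1[C@H](O)CC(C)=C | intermediate
8 | (3S,4R)-4-hydroxy-3-(2-hydroxypropan-2-yl)-N-methoxy-N,6-dimethylhept-6-enamide | CON(C)C(=O)C[C@@H]([C@H](O)CC(C)=C)C(C)(C)O | intermediate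
9 | N-methoxy-N-methyl-2-[(5S,6R)-2,2,4,4-tetramethyl-6-(2-methylprop-2-en-1-yl)-1,3-dioxan-5-yl]acetamide | CON(C)C(=O)C[C@H]1[C@@H](CC(C)=C)OC(C)(C)OC1(C)C | intermediate
10 | vinylmagnesium bromide | C=C[Mg]Br | starting material
11 | 1-[(5S,6R)-2,2,4,4-tetramethyl-6-(2-methylprop-2-en-1-yl)-1,3-dioxan-5-yl]but-3-en-2-one | C=CC(=O)C[C@H]1[C@@H](CC(C)=C)OC(C)(C)OC1(C)C | intermediate
12 | (4aS,9aR)-2,2,4,4,8-pentamethyl-4a,5,9,9a-tetrahydro-4H-cyclohepta[d][1,3]dioxin-6-one | CC1=CC(=O)C[C@H]2[C@@H](C1)OC(C)(C)OC2(C)C | intermediate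
13 | dimethyl(phenyl)silyl enol ether (C6=C7) of (4aS,8S,9aR)-2,2,4,4,8-pentamethylhexahydro-4H-cyclohepta[d][1,3]dioxin-6(5H)-one | C[C@@H]1C=C(O[Si](C)(C)c2ccccc2)C[C@H]3[C@@H](C1)OC(C)(C)OC3(C)C | intermediate
14 | (4aS,7S,8S,9aR)-7-[(dimethylamino)methyl]-2,2,4,4,8-pentamethylhexahydro-4H-cyclohepta[d][1,3]dioxin-6(5H)-one | C[C@H]1C[C@H]2OC(C)(C)OC(C)(C)[C@H]2CC(=O)[C@@H]1CN(C)C | intermediate
15 | propanal | CCC=O | starting material
16 | (4aS,8S,9aR)-2,2,4,4,8-pentamethyl-7-methylidenehexahydro-4H-cyclohepta[d][1,3]dioxin-6(5H)-one | C[C@H]1C[C@H]2OC(C)(C)OC(C)(C)[C@H]2CC(=O)C1=C | intermediate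
17 | (4aS,7R,8S,9aR)-2,2,4,4,8-pentamethyl-7-(2-oxobutyl)hexahydro-4H-cyclohepta[d][1,3]dioxin-6(5H)-one | C[C@H]1C[C@H]2OC(C)(C)OC(C)(C)[C@H]2CC(=O)[C@@H]1CC(=O)CC | intermediate
18 | acetonide of 19 (O6 and the side-chain oxygen bridged by CMe2 as a cis-fused 2,2,4,4-tetramethyl-1,3-dioxane on the (5S,6R,8S,8aR)-hydroazulenone) | CC1=C2C[C@H]3[C@@H](C[C@H](C)[C@H]2CC1=O)OC(C)(C)OC3(C)C | intermediate
19 | (5S,6R,8S,8aR)-6-hydroxy-5-(2-hydroxypropan-2-yl)-3,8-dimethyl-4,5,6,7,8,8a-hexahydroazulen-2(1H)-one | CC1=C2C[C@@H]([C@H](O)C[C@H](C)[C@H]2CC1=O)C(C)(C)O | intermediate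
20 | (5S,6R,8S,8aR)-5-(2-hydroxypropan-2-yl)-3,8-dimethyl-2-oxo-1,2,4,5,6,7,8,8a-octahydroazulen-6-yl propanoate | CCC(=O)O[C@@H]1C[C@H](C)[C@H]2CC(=O)C(C)=C2C[C@@H]1C(C)(C)O | intermediate
21 | (5S,6R,8S,8aR)-5-[2-(acetyloxy)propan-2-yl]-3,8-dimethyl-2-oxo-1,2,4,5,6,7,8,8a-octahydroazulen-6-yl propanoate | CCC(=O)O[C@@H]1C[C@H](C)[C@H]2CC(=O)C(C)=C2C[C@@H]1C(C)(C)OC(C)=O | target

**Step count:** 13 steps in total; the longest linear sequence is 13 steps, from 1.

**Steps most likely to fail**

Step 10. The acyl-anion addition to the α-substituted exocyclic enone may be slow enough that enone dimerisation and aldehyde self-condensation take over, or the ring-fusion centre may not equilibrate cleanly before cyclisation. The fallback sets out from 14 and replaces the catalytic acyl anion by a nitronate. Heating 14 with 1-nitropropane and DBU in MeCN should release enone 16 in situ and give, by Michael addition, (4aS,7R,8S,9aR)-2,2,4,4,8-pentamethyl-7-(2-nitrobutyl)hexahydro-4H-cyclohepta[d][1,3]dioxin-6(5H)-one F1 (both epimers at the nitro-bearing carbon). A Nef reaction of its sodium nitronate (NaOMe, MeOH; then O3, −78 °C; Me2S) should give diketone 17, now isolated, and KOH in EtOH at 70 °C should close ring A. The fallback comes back to the route at 18.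

Step 9. Hydride delivery to the flexible seven-membered enone may discriminate its faces poorly, or hydrocupration of the β,β-disubstituted position may stall. The fallback sets out from 12 and uses dissolving-metal reduction (Li, NH3/THF, t-BuOH 1 equiv, −78 °C), in which the β-carbanion is protonated after it can relax to the more stable geometry. Trapping the regiodefined lithium enolate with TMSCl/Et3N should give the trimethylsilyl enol ether (C6=C7) of the (8S)-ketone F2. Treating F2 with [CH2=NMe2]I in CH2Cl2 returns to the route at 14.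

Step 13. The neighbouring propanoyl group may shift to the tertiary oxygen, or the tertiary alcohol may dehydrate under Lewis acid, during acetylation. The fallback sets out from 19 and changes the order of esterification so that no migratable ester is present when the tertiary alcohol is acylated. TESCl and imidazole in DMF should silylate only the secondary alcohol to give (5S,6R,8S,8aR)-5-(2-hydroxypropan-2-yl)-3,8-dimethyl-6-[(triethylsilyl)oxy]-4,5,6,7,8,8a-hexahydroazulen-2(1H)-one F3. Ac2O, DMAP and Et3N at 40 °C should give 2-[(5S,6R,8S,8aR)-3,8-dimethyl-2-oxo-6-[(triethylsilyl)oxy]-1,2,4,5,6,7,8,8a-octahydroazulen-5-yl]propan-2-yl acetate F4. HF·pyridine in THF should free 2-[(5S,6R,8S,8aR)-6-hydroxy-3,8-dimethyl-2-oxo-1,2,4,5,6,7,8,8a-octahydroazulen-5-yl]propan-2-yl acetate F5. Propanoic anhydride, pyridine and DMAP at 0 °C then return to the route at 21.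

Further compounds
F1 | step 10 | (4aS,7R,8S,9aR)-2,2,4,4,8-pentamethyl-7-(2-nitrobutyl)hexahydro-4H-cyclohepta[d][1,3]dioxin-6(5H)-one | C[C@H]1C[C@H]2OC(C)(C)OC(C)(C)[C@H]2CC(=O)[C@@H]1CC(CC)[N+](=O)[O-]
F2 | step 9 | trimethylsilyl enol ether (C6=C7) of (4aS,8S,9aR)-2,2,4,4,8-pentamethylhexahydro-4H-cyclohepta[d][1,3]dioxin-6(5H)-one | C[C@@H]1C=C(O[Si](C)(C)C)C[C@H]2[C@@H](C1)OC(C)(C)OC2(C)C
F3 | step 13 | (5S,6R,8S,8aR)-5-(2-hydroxypropan-2-yl)-3,8-dimethyl-6-[(triethylsilyl)oxy]-4,5,6,7,8,8a-hexahydroazulen-2(1H)-one | CC[Si](CC)(CC)O[C@@H]1C[C@H](C)[C@H]2CC(=O)C(C)=C2C[C@@H]1C(C)(C)O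
F4 | step 13 | 2-[(5S,6R,8S,8aR)-3,8-dimethyl-2-oxo-6-[(triethylsilyl)oxy]-1,2,4,5,6,7,8,8a-octahydroazulen-5-yl]propan-2-yl acetate | CC[Si](CC)(CC)O[C@@H]1C[C@H](C)[C@H]2CC(=O)C(C)=C2C[C@@H]1C(C)(C)OC(C)=O
F5 | step 13 | 2-[(5S,6R,8S,8aR)-6-hydroxy-3,8-dimethyl-2-oxo-1,2,4,5,6,7,8,8a-octahydroazulen-5-yl]propan-2-yl acetate | O[C@@H]1C[C@H](C)[C@H]2CC(=O)C(C)=C2C[C@@H]1C(C)(C)OC(C)=O
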